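**Strategy**

The dihydrofuran ring B (O1–C2–C3–C3a–C7a) is disconnected across O1–C7a and C2–C3, so that the C2 carbinol unit derives from a vanillic acyl group and C3/C7a from an ortho-triflyloxy styrene. The key step exploits the fact that C3 is a benzylic, methyl-bearing carbon ortho to the aryl carbon C7a that carries O1: the vinyl group is a latent chiral benzylic nucleophile, the triflate an aryl electrophile. In one flask, copper hydride hydroacylation of styrene 8 with anhydride 12 and in situ ketone reduction set C3 and C2, and palladium-catalysed aryl etherification closes ring B. The side-chain diol comes from (S)-lactaldehyde by Felkin–Anh arylation.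

Key step: step 7

**Remarks and assumptions**

- Locants: dihydrobenzofuran O1, C2, C3, C3a, C4–C7, C7a; side chain C1′ (benzylic), C2′, C3′. TBS = tert-butyldimethylsilyl, TIPS = triisopropylsilyl, Tf = trifluoromethanesulfonyl.
- Compounds 1, 4 and 9 are taken as commercial.
- (S,S)-Ph-BPE [1,2-bis((2S,5S)-2,5-diphenylphospholan-1-yl)ethane] is assumed to deliver hydride to the vinyl face that gives the (S)-configured benzylic copper centre (C3). Should the sense be the opposite, (R,R)-Ph-BPE is used and nothing else changes.
- The anhydride 12 is built from two molecules of acid 11; in step 6 the second molecule is entered as the atom-contributing partner.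

**Route**

Step 1
Reactants: 1 5-bromo-2-hydroxy-3-methoxybenzaldehyde
Product: 2 4-bromo-2-formyl-6-methoxyphenyl trifluoromethanesulfonate
Conditions: Tf2O, pyridine, CH2Cl2, 0 °C to rt
Reagents that add atoms: trifluoromethanesulfonic anhydride, O=S(=O)(OS(=O)(=O)C(F)(F)F)C(F)(F)F
Why: O-sulfonylation of the phenol turns the oxygen substituent on the future C7a into the aryl electrophile needed for ring closure, and the aldehyde is untouched under pyridine buffering.

Step 2
Reactants: 2 4-bromo-2-formyl-6-methoxyphenyl trifluoromethanesulfonate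
Product: 3 4-bromo-2-ethenyl-6-methoxyphenyl trifluoromethanesulfonate
Conditions: MePPh3Br, KN(SiMe3)2, THF, 0 °C; then 2, −78 °C to 0 °C
Reagents that add atoms: methyltriphenylphosphonium bromide, C[P+](c1ccccc1)(c1ccccc1)c1ccccc1.[Br-]
Why: Wittig methylenation installs the vinyl group that becomes C3 and its methyl, the non-stabilised ylide reacting with the aldehyde far faster than with the sulfonate ester at low temperature.

Step 3
Reactants: 3 4-bromo-2-ethenyl-6-methoxyphenyl trifluoromethanesulfonate; 4 (2S)-2-(tert-butyldimethylsilyloxy)propanal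
Product: 7 2-ethenyl-4-[(1R,2S)-1-hydroxy-2-(tert-butyldimethylsilyloxy)propyl]-6-methoxyphenyl trifluoromethanesulfonate, via aryllithium 5 (not isolated), via aryltitanium triisopropoxide 6 (not isolated)
Conditions: n-BuLi, THF, −78 °C; ClTi(OiPr)3, −78 °C; then 4, −78 to −20 °C; aq NH4Cl
Reagents that add atoms: none
Why: Bromine–lithium exchange at −78 °C is faster than addition of n-BuLi to the styrene or attack at the sulfonate, and the non-chelating aryltitanium reagent should add to the α-silyloxy aldehyde in the Felkin–Anh mode (OTBS antiperiplanar to the incoming aryl), which sets C1′ as R next to the lactate-derived (S)-C2′ (1,2-anti, erythro); the minor syn isomer is removed by chromatography.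

Step 4
Reactants: 7 2-ethenyl-4-[(1R,2S)-1-hydroxy-2-(tert-butyldimethylsilyloxy)propyl]-6-methoxyphenyl trifluoromethanesulfonate
Product: 8 4-[(1R,2S)-1,2-bis(tert-butyldimethylsilyloxy)propyl]-2-ethenyl-6-methoxyphenyl trifluoromethanesulfonate
Conditions: TBSOTf, 2,6-lutidine, CH2Cl2, −40 to 0 °C
Reagents that add atoms: tert-butyldimethylsilyl trifluoromethanesulfonate, CC(C)(C)[Si](C)(C)OS(=O)(=O)C(F)(F)F
Why: Silyl triflate silylation masks the hindered benzylic hydroxyl so that no O–H consumes hydride or competes as a nucleophile in step 7, and any silyl shift between O1′ and O2′ that occurred in step 3 is levelled because both oxygens end up silylated.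

Step 5
Reactants: 9 4-hydroxy-3-methoxybenzoic acid (vanillic acid)
Product: 11 3-methoxy-4-(triisopropylsilyloxy)benzoic acid, via bis-silylated vanillate 10 (not isolated)
Conditions: TIPSCl, imidazole, DMF, rt; then K2CO3, MeOH/THF/H2O, 0 °C; citric acid work-up
Reagents that add atoms: chlorotri(propan-2-yl)silane, CC(C)[Si](Cl)(C(C)C)C(C)C
Why: Exhaustive silylation followed by selective hydrolysis of the much more labile silyl ester leaves the phenol masked as a TIPS ether that tolerates hydride, phosphate base and heat.

Step 6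
Reactants: 11 3-methoxy-4-(triisopropylsilyloxy)benzoic acid (two molecules per molecule of product; the second is entered below)
Product: 12 3-methoxy-4-(triisopropylsilyloxy)benzoic anhydride
Conditions: DCC (0.5 equiv relative to total acid 11), CH2Cl2, 0 °C to rt; filtration
Reagents that add atoms: second molecule of acid 11, 3-methoxy-4-(triisopropylsilyloxy)benzoic acid, COc1cc(C(=O)O)ccc1O[Si](C(C)C)(C(C)C)C(C)C
Why: In this carbodiimide dehydration DCC activates one molecule of 11 as its O-acylisourea, which is acylated at oxygen by the carboxyl group of a second molecule of 11 to give the symmetrical aryl carboxylic anhydride (the acyl donor class that the copper hydride coupling requires) while the elements of water end up in N,N'-dicyclohexylurea.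

Step 7
Reactants: 8 4-[(1R,2S)-1,2-bis(tert-butyldimethylsilyloxy)propyl]-2-ethenyl-6-methoxyphenyl trifluoromethanesulfonate; 12 3-methoxy-4-(triisopropylsilyloxy)benzoic anhydride
Product: 16 {4-[(2S,3S)-5-[(1R,2S)-1,2-bis(tert-butyldimethylsilyloxy)propyl]-7-methoxy-3-methyl-2,3-dihydro-1-benzofuran-2-yl]-2-methoxyphenoxy}tri(propan-2-yl)silane, via ketone 13 (not isolated), via silyl ether 14 (not isolated), via alcohol 15 (not isolated)
Conditions: Cu(OAc)2 (5 mol%), (S,S)-Ph-BPE (5.5 mol%), MeSiH(OMe)2 (5 equiv), THF, 40 °C; MeOH, rt, then evaporation; Pd2(dba)3 (3 mol%), RockPhos (8 mol%), K3PO4 (4 equiv), toluene, 90 °C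
Reagents that add atoms: none
Why: A ligated copper hydride adds across the vinyl group of 8 with copper at the benzylic carbon, this alkylcopper is acylated by anhydride 12 to give ketone 13 (C2–C3 bond), a second copper hydride cycle reduces 13 to silyl ether 14, methanol frees alcohol 15, and zerovalent palladium then inserts into the C7a–OTf bond and forms the O1–C7a bond by reductive elimination from the aryl palladium alkoxide. The closest known reaction types are the copper hydride catalysed reductive coupling of vinyl arenes with aryl carboxylic anhydrides to 1,2-diarylpropan-1-ols and the palladium-catalysed intramolecular etherification of 2-(2-haloaryl)ethanols. Ring B closes as a five-membered ring by C(sp2)–O reductive elimination from a six-membered oxapalladacycle, with retention at C2 and C3. C3 is set as S by the chiral bisphosphine in the enantio-determining hydrocupration, and C2 is set as S in the hydride addition to 13, which should follow the Felkin–Anh mode (hydride anti to the aryl group on C3) and gives the 1,2-relationship that becomes trans in the ring. The step needs hydrocupration of the vinyl group ahead of anhydride reduction and survival of the triflate until the palladium stage, which the substrate secures because the styrene is its only π bond reactive toward copper hydride, every hydroxyl is silylated and the aryl triflate is inert to copper hydride; β-hydride elimination at palladium is held back by the bulky biaryl phosphine.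

Step 8
Reactants: 16 {4-[(2S,3S)-5-[(1R,2S)-1,2-bis(tert-butyldimethylsilyloxy)propyl]-7-methoxy-3-methyl-2,3-dihydro-1-benzofuran-2-yl]-2-methoxyphenoxy}tri(propan-2-yl)silane
Product: 17 (1R,2S)-1-[(2S,3S)-2-(4-hydroxy-3-methoxyphenyl)-7-methoxy-3-methyl-2,3-dihydro-1-benzofuran-5-yl]propane-1,2-diol
Conditions: Bu4NF, AcOH, THF, 0 °C to rt
Reagents that add atoms: none
Why: Fluoride cleaves the aryl TIPS ether and both alkyl TBS ethers in one operation, and the acetic acid buffer keeps the liberated phenol protonated so that the benzylic C2–O1 bond is not opened through a para-quinone methide.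

**Compound list**

1 | 5-bromo-2-hydroxy-3-methoxybenzaldehyde | COc1cc(Br)cc(C=O)c1O | starting material
2 | 4-bromo-2-formyl-6-methoxyphenyl trifluoromethanesulfonate | COc1cc(Br)cc(C=O)c1OS(=O)(=O)C(F)(F)F | intermediate
3 | 4-bromo-2-ethenyl-6-methoxyphenyl trifluoromethanesulfonate | COc1cc(Br)cc(C=C)c1OS(=O)(=O)C(F)(F)F | intermediate
4 | (2S)-2-(tert-butyldimethylsilyloxy)propanal | C[C@H](O[Si](C)(C)C(C)(C)C)C=O | starting material
5 | [3-ethenyl-5-methoxy-4-(trifluoromethanesulfonyloxy)phenyl]lithium | [Li]c1cc(OC)c(OS(=O)(=O)C(F)(F)F)c(C=C)c1 | intermediate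
6 | [3-ethenyl-5-methoxy-4-(trifluoromethanesulfonyloxy)phenyl]titanium triisopropoxide | CC(C)O[Ti](OC(C)C)(OC(C)C)c1cc(OC)c(OS(=O)(=O)C(F)(F)F)c(C=C)c1 | intermediate
7 | 2-ethenyl-4-[(1R,2S)-1-hydroxy-2-(tert-butyldimethylsilyloxy)propyl]-6-methoxyphenyl trifluoromethanesulfonate | C=Cc1cc([C@@H](O)[C@H](C)O[Si](C)(C)C(C)(C)C)cc(OC)c1OS(=O)(=O)C(F)(F)F | intermediate
8 | 4-[(1R,2S)-1,2-bis(tert-butyldimethylsilyloxy)propyl]-2-ethenyl-6-methoxyphenyl trifluoromethanesulfonate | C=Cc1cc([C@@H](O[Si](C)(C)C(C)(C)C)[C@H](C)O[Si](C)(C)C(C)(C)C)cc(OC)c1OS(=O)(=O)C(F)(F)F | intermediate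
9 | 4-hydroxy-3-methoxybenzoic acid (vanillic acid) | COc1cc(C(=O)O)ccc1O | starting material
10 | triisopropylsilyl 3-methoxy-4-(triisopropylsilyloxy)benzoate | COc1cc(C(=O)O[Si](C(C)C)(C(C)C)C(C)C)ccc1O[Si](C(C)C)(C(C)C)C(C)C | intermediate
11 | 3-methoxy-4-(triisopropylsilyloxy)benzoic acid | COc1cc(C(=O)O)ccc1O[Si](C(C)C)(C(C)C)C(C)C | intermediate
12 | 3-methoxy-4-(triisopropylsilyloxy)benzoic anhydride | COc1cc(C(=O)OC(=O)c2ccc(O[Si](C(C)C)(C(C)C)C(C)C)c(OC)c2)ccc1O[Si](C(C)C)(C(C)C)C(C)C | intermediate
13 | 4-[(1R,2S)-1,2-bis(tert-butyldimethylsilyloxy)propyl]-2-methoxy-6-[(2S)-1-[3-methoxy-4-(triisopropylsilyloxy)phenyl]-1-oxopropan-2-yl]phenyl trifluoromethanesulfonate | COc1cc(C(=O)[C@@H](C)c2cc([C@@H](O[Si](C)(C)C(C)(C)C)[C@H](C)O[Si](C)(C)C(C)(C)C)cc(OC)c2OS(=O)(=O)C(F)(F)F)ccc1O[Si](C(C)C)(C(C)C)C(C)C | intermediate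
14 | 4-[(1R,2S)-1,2-bis(tert-butyldimethylsilyloxy)propyl]-2-[(1S,2S)-1-[dimethoxy(methyl)silyloxy]-1-[3-methoxy-4-(triisopropylsilyloxy)phenyl]propan-2-yl]-6-methoxyphenyl trifluoromethanesulfonate | COc1cc([C@@H](O[Si](C)(OC)OC)[C@@H](C)c2cc([C@@H](O[Si](C)(C)C(C)(C)C)[C@H](C)O[Si](C)(C)C(C)(C)C)cc(OC)c2OS(=O)(=O)C(F)(F)F)ccc1O[Si](C(C)C)(C(C)C)C(C)C | intermediate
15 | 4-[(1R,2S)-1,2-bis(tert-butyldimethylsilyloxy)propyl]-2-[(1S,2S)-1-hydroxy-1-[3-methoxy-4-(triisopropylsilyloxy)phenyl]propan-2-yl]-6-methoxyphenyl trifluoromethanesulfonate | COc1cc([C@@H](O)[C@@H](C)c2cc([C@@H](O[Si](C)(C)C(C)(C)C)[C@H](C)O[Si](C)(C)C(C)(C)C)cc(OC)c2OS(=O)(=O)C(F)(F)F)ccc1O[Si](C(C)C)(C(C)C)C(C)C | intermediate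
16 | {4-[(2S,3S)-5-[(1R,2S)-1,2-bis(tert-butyldimethylsilyloxy)propyl]-7-methoxy-3-methyl-2,3-dihydro-1-benzofuran-2-yl]-2-methoxyphenoxy}tri(propan-2-yl)silane | COc1cc([C@H]2Oc3c(OC)cc([C@@H](O[Si](C)(C)C(C)(C)C)[C@H](C)O[Si](C)(C)C(C)(C)C)cc3[C@@H]2C)ccc1O[Si](C(C)C)(C(C)C)C(C)C | intermediate
17 | (1R,2S)-1-[(2S,3S)-2-(4-hydroxy-3-methoxyphenyl)-7-methoxy-3-methyl-2,3-dihydro-1-benzofuran-5-yl]propane-1,2-diol | COc1cc([C@H]2Oc3c(OC)cc([C@@H](O)[C@H](C)O)cc3[C@@H]2C)ccc1O | target

**Step count**

Total step count: 8.
Longest linear sequence: 6 steps (1, 2, 3, 4, 7, 8, from compound 1).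

**Steps most likely to fail**

Step 7. Four processes threaten it:
- the three catalytic events may not tolerate one another in one flask (hydrodetriflation at palladium by residual silane, binding of the bisphosphine to palladium);
- hydride delivery to ketone 13 may show poor facial selectivity at C2;
- β-hydride elimination may compete with C–O reductive elimination;
- the alkoxide may attack the sulfonyl sulfur, so that triflyl transfer precedes ring closure.

Fallback, setting out from 8 and 12 and returning at 16: the events are separated and C2 is set by substrate control. The copper hydride coupling is run with 1.2 equiv of silane at rt so that it stops at ketone 13, which is isolated. Ketone 13 is reduced with LiBH(sBu)3 in THF at −78 °C (Felkin–Anh, hydride anti to the aryl group on C3) to alcohol 15, which is purified. Alcohol 15 is cyclised in a separate flask, free of copper and silane, with Pd2(dba)3, RockPhos and K3PO4 in toluene at 90 °C. This fallback makes no compound outside the list (none F0).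

Step 3. Facial selectivity in the aryl addition may be poor, giving erosion of the erythro relationship at C1′. Competing addition of n-BuLi to the styrene or attack at the sulfonate may also consume material.

Fallback, setting out from 3 and returning at 8: C1′ is set by chelation-controlled reduction in place of aldehyde addition.
- Aryllithium 5 is acylated at −78 °C with (2S)-2-(tert-butyldimethylsilyloxy)-N-methoxy-N-methylpropanamide (C[C@H](O[Si](C)(C)C(C)(C)C)C(=O)N(C)OC) to give the α-silyloxy ketone 2-ethenyl-6-methoxy-4-[(2S)-2-(tert-butyldimethylsilyloxy)propanoyl]phenyl trifluoromethanesulfonate F1.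
- HF·pyridine in MeCN frees the α-hydroxy ketone 2-ethenyl-4-[(2S)-2-hydroxypropanoyl]-6-methoxyphenyl trifluoromethanesulfonate F2.
- Zn(BH4)2 in Et2O at −20 °C reduces F2 through the five-membered zinc chelate, hydride arriving from the face of the C2′–H, to the erythro diol 4-[(1R,2S)-1,2-dihydroxypropyl]-2-ethenyl-6-methoxyphenyl trifluoromethanesulfonate F3.
- TBSOTf (2.5 equiv) and 2,6-lutidine then give 8.

Step 6. The O-acylisourea may rearrange to the N-acylurea, and the anhydride may hydrolyse during isolation; residual free acid would then consume hydride in step 7.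

Fallback, setting out from 11 and returning at 12: the anhydride is made by acyl substitution in place of dehydration. Half of acid 11 is converted with oxalyl chloride and catalytic DMF in CH2Cl2 into 3-methoxy-4-(triisopropylsilyloxy)benzoyl chloride F4. F4 is combined with the other half of 11 and Et3N in CH2Cl2 at 0 °C to give 12.

**Further compounds**

F0 | step 7 | none | none
F1 | step 3 | 2-ethenyl-6-methoxy-4-[(2S)-2-(tert-butyldimethylsilyloxy)propanoyl]phenyl trifluoromethanesulfonate | C=Cc1cc(C(=O)[C@H](C)O[Si](C)(C)C(C)(C)C)cc(OC)c1OS(=O)(=O)C(F)(F)F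
F2 | step 3 | 2-ethenyl-4-[(2S)-2-hydroxypropanoyl]-6-methoxyphenyl trifluoromethanesulfonate | C=Cc1cc(C(=O)[C@H](C)O)cc(OC)c1OS(=O)(=O)C(F)(F)F
F3 | step 3 | 4-[(1R,2S)-1,2-dihydroxypropyl]-2-ethenyl-6-methoxyphenyl trifluoromethanesulfonate | C=Cc1cc([C@@H](O)[C@H](C)O)cc(OC)c1OS(=O)(=O)C(F)(F)F
F4 | step 6 | 3-methoxy-4-(triisopropylsilyloxy)benzoyl chloride | COc1cc(C(=O)Cl)ccc1O[Si](C(C)C)(C(C)C)C(C)C
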